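**Retrosynthetic overview**

- The strategy rests on the C2 axis through the C8–C8' bond of the acyclic 2,3-dibenzylbutane-1,4-diol core: two adjacent CH stereocentres (8R,8'R), each carrying one CH2OH and one 4-hydroxy-3,5-dimethoxybenzyl group. The only rings are the two benzene rings.
- The two ArO–benzyl bonds are cleaved last. Each CH2OH is traced back to a vinyl group (C=C cleavage, then reduction), which exposes a (3S,4S)-3,4-bis(arylmethyl)hexa-1,5-diene.
- The C3–C4 bond of that diene (the future C8–C8') is cut into two identical (E)-4-arylbut-2-enyl halves, a pinacol boronate and a chloride, joined by Pd-catalysed asymmetric allyl–allyl coupling.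
- Both halves come from one allylic acetate, made by cross-metathesis of O-benzyl methoxyeugenol with (Z)-but-2-ene-1,4-diyl diacetate.
- Ring order: no ring is formed at any stage; both benzene rings arrive intact in methoxyeugenol.

Key step: step 6

Assumption: the (S)-antipode of the biaryl bis(di-2-furylphosphine) ligand is taken to deliver the (3S,4S)-diene. A small pilot run carried through to the target and read against the (8R,8'R) series by sign of rotation and chiral HPLC fixes this choice, and the (R)-antipode is swapped in with no other change if the sense is reversed.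

**Route**

Step 1
Reactants: 1 4-allyl-2,6-dimethoxyphenol (methoxyeugenol); 2 benzyl bromide
Product: 3 5-allyl-2-(benzyloxy)-1,3-dimethoxybenzene
Conditions: BnBr (1.1 equiv), K2CO3 (1.5 equiv), DMF, rt
Reagents that add atoms: benzyl bromide (compound 2), BrCc1ccccc1
Why: Williamson etherification of the phenoxide with a reactive benzylic bromide should be clean, and the benzyl ether should withstand Ru, Ni and Pd(0) catalysis, OsO4, periodate and borohydride and leave at the end by hydrogenolysis.

Step 2
Reactants: 3 5-allyl-2-(benzyloxy)-1,3-dimethoxybenzene; 4 (Z)-but-2-ene-1,4-diyl diacetate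
Product: 5 (E)-4-[4-(benzyloxy)-3,5-dimethoxyphenyl]but-2-en-1-yl acetate
Conditions: 4 (3 equiv), Hoveyda–Grubbs II (2 mol%), 1,4-benzoquinone (10 mol%), CH2Cl2, 40 °C
Reagents that add atoms: (Z)-but-2-ene-1,4-diyl diacetate (compound 4), CC(=O)OC/C=C\COC(C)=O
Why: Ru-carbene olefin cross-metathesis of a terminal allylarene with excess symmetrical diacetate should favour the E cross product over the homodimer of 3, the terminal CH2 of 3 leaving with one CH2OAc arm of 4 as allyl acetate, while benzoquinone quenches the Ru hydrides that would move the double bond into conjugation with the arene.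

Step 3
Reactants: 5 (E)-4-[4-(benzyloxy)-3,5-dimethoxyphenyl]but-2-en-1-yl acetate; 6 bis(pinacolato)diboron
Product: 7 2-{(E)-4-[4-(benzyloxy)-3,5-dimethoxyphenyl]but-2-en-1-yl}-4,4,5,5-tetramethyl-1,3,2-dioxaborolane
Conditions: B2pin2 (1.2 equiv), Ni(cod)2 (5 mol%), PCy3 (10 mol%), EtOAc, rt
Reagents that add atoms: bis(pinacolato)diboron (compound 6), CC1(C)OB(OC1(C)C)B1OC(C)(C)C(C)(C)O1
Why: Miyaura-type allylic borylation, in which oxidative addition of the allylic acetate to Ni(0), acetate-assisted transmetalation with the diboron and C–B reductive elimination at the unhindered terminus should give the linear E-allylboronate, with the mild temperature keeping β-hydride loss toward the arylbutadiene slow.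

Step 4
Reactants: 5 (E)-4-[4-(benzyloxy)-3,5-dimethoxyphenyl]but-2-en-1-yl acetate
Product: 8 (E)-4-[4-(benzyloxy)-3,5-dimethoxyphenyl]but-2-en-1-ol
Conditions: K2CO3 (0.2 equiv), MeOH, rt
Reagents that add atoms: none
Why: Base-catalysed transesterification (Zemplén-type methanolysis) should remove the acetate as methyl acetate, and nothing else in the molecule is base-labile.

Step 5
Reactants: 8 (E)-4-[4-(benzyloxy)-3,5-dimethoxyphenyl]but-2-en-1-ol
Product: 10 2-(benzyloxy)-5-[(E)-4-chlorobut-2-en-1-yl]-1,3-dimethoxybenzene, via allylic mesylate 9 (not isolated)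
Conditions: MsCl (1.2 equiv), 2,4,6-collidine (1.5 equiv), LiCl (3 equiv), DMF, 0 °C
Reagents that add atoms: methanesulfonyl chloride, CS(=O)(=O)Cl; lithium chloride, [Li+].[Cl-]
Why: Mesylation followed by SN2 displacement with chloride under near-neutral conditions should give the primary allylic chloride without SN2' transposition or change of alkene geometry, and it avoids any electrophilic chlorine source that could attack the electron-rich arene.

Step 6
Reactants: 7 2-{(E)-4-[4-(benzyloxy)-3,5-dimethoxyphenyl]but-2-en-1-yl}-4,4,5,5-tetramethyl-1,3,2-dioxaborolane (1.2 equiv); 10 2-(benzyloxy)-5-[(E)-4-chlorobut-2-en-1-yl]-1,3-dimethoxybenzene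
Product: 11 (3S,4S)-3,4-bis[4-(benzyloxy)-3,5-dimethoxybenzyl]hexa-1,5-diene
Conditions: Pd2(dba)3 (2.5 mol%), (S)-MeO-furyl-BIPHEP [(S)-(6,6'-dimethoxybiphenyl-2,2'-diyl)bis(di-2-furylphosphine)] (5 mol%), CsF (3 equiv), THF, rt
Reagents that add atoms: none
Why: Oxidative addition of 10 to Pd(0) and fluoride-assisted transmetalation from 7 should give a bis(allyl)palladium that the small-bite-angle chelating diphosphine holds as a bis(η1-allyl) complex, which collapses by a chair-like, Cope-type 3,3'-reductive elimination that joins the two arylmethyl-bearing γ-carbons. The closest known reaction type is the Pd-catalysed enantio- and diastereoselective allyl–allyl cross-coupling of γ-substituted allylboronates with γ-substituted allyl chlorides. No ring closes, and the step forms one C–C σ bond (the future C8–C8') and releases two vinyl groups. Both stereocentres arise in this single event: the threo (C2) relative configuration comes from the chair transition state with both arylmethyl groups pseudo-equatorial on E-allyl ligands, and the absolute configuration comes from the C2-symmetric ligand, which selects one of the two enantiomeric chair pairings. The step needs branched–branched regioselectivity, threo diastereoselectivity and one enantiomer, which should be secured by the chelate-enforced 3,3' pathway, by fast π–σ–π equilibration that funnels any Z material into the E allyl geometry, and by the identity of the two allyl ligands, so that allyl scrambling or homocoupling gives the same diene. β-Hydride loss from the benzylic CH2 should be outrun by reductive elimination from the electron-poor furylphosphine complex at room temperature with a slight excess of boronate, and 11 is kept far below Cope temperatures.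

Step 7
Reactants: 11 (3S,4S)-3,4-bis[4-(benzyloxy)-3,5-dimethoxybenzyl]hexa-1,5-diene
Product: 12 (3R,4R)-3,4-bis[4-(benzyloxy)-3,5-dimethoxybenzyl]hexane-1,2,5,6-tetraol (mixture of epimers at C2 and C5)
Conditions: OsO4 (4 mol%), NMO (3 equiv), acetone/t-BuOH/H2O, rt; Na2SO3 quench
Reagents that add atoms: osmium tetroxide (catalytic oxygen carrier), O=[Os](=O)(=O)=O; N-methylmorpholine N-oxide, C[N+]1([O-])CCOCC1; water, O
Why: Upjohn dihydroxylation, in which the [3+2] addition of OsO4 to the two monosubstituted alkenes should be much faster than any attack on the alkoxyarenes or benzyl ethers; C3 and C4 are untouched, and the unselective new carbinol centres vanish in the next step.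

Step 8
Reactants: 12 (3R,4R)-3,4-bis[4-(benzyloxy)-3,5-dimethoxybenzyl]hexane-1,2,5,6-tetraol
Product: 13 (2R,3R)-2,3-bis[4-(benzyloxy)-3,5-dimethoxybenzyl]butanedial
Conditions: NaIO4 (2.5 equiv), THF/pH 7 phosphate buffer, 0 °C; cold extractive work-up, crude used at once
Reagents that add atoms: none
Why: Malaprade glycol cleavage through cyclic periodate esters should cut both terminal diols to the aldehyde and formaldehyde, and neutral pH, low temperature and short contact should keep the α-stereocentres from enolising and the 1,4-dialdehyde from cyclising toward a furan.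

Step 9
Reactants: 13 (2R,3R)-2,3-bis[4-(benzyloxy)-3,5-dimethoxybenzyl]butanedial
Product: 14 (2R,3R)-2,3-bis[4-(benzyloxy)-3,5-dimethoxybenzyl]butane-1,4-diol
Conditions: NaBH4 (3 equiv), THF/MeOH, −20 to 0 °C; recrystallisation
Reagents that add atoms: none
Why: Borohydride reduction of the aldehydes should be faster than α-epimerisation at low temperature and breaks no bond at the stereocentres, and recrystallisation of the diol should raise the diastereomeric and enantiomeric purity.

Step 10
Reactants: 14 (2R,3R)-2,3-bis[4-(benzyloxy)-3,5-dimethoxybenzyl]butane-1,4-diol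
Product: 15 (2R,3R)-2,3-bis(4-hydroxy-3,5-dimethoxybenzyl)butane-1,4-diol (5,5'-dimethoxysecoisolariciresinol)
Conditions: H2 (1 atm), 10% Pd/C, EtOAc/EtOH, rt
Reagents that add atoms: none
Why: Heterogeneous catalytic hydrogenolysis should cleave only the two benzyl aryl ether C–O bonds, leaving the methyl ethers, the primary alcohols and the benzylic C–C bonds at the stereocentres untouched.

**Compound list**

1 | 4-allyl-2,6-dimethoxyphenol (methoxyeugenol) | C=CCc1cc(OC)c(O)c(OC)c1 | starting material
2 | benzyl bromide | BrCc1ccccc1 | starting material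
3 | 5-allyl-2-(benzyloxy)-1,3-dimethoxybenzene | C=CCc1cc(OC)c(OCc2ccccc2)c(OC)c1 | intermediate
4 | (Z)-but-2-ene-1,4-diyl diacetate | CC(=O)OC/C=C\COC(C)=O | starting material
5 | (E)-4-[4-(benzyloxy)-3,5-dimethoxyphenyl]but-2-en-1-yl acetate | CC(=O)OC/C=C/Cc1cc(OC)c(OCc2ccccc2)c(OC)c1 | intermediate
6 | bis(pinacolato)diboron | CC1(C)OB(OC1(C)C)B1OC(C)(C)C(C)(C)O1 | starting material
7 | 2-{(E)-4-[4-(benzyloxy)-3,5-dimethoxyphenyl]but-2-en-1-yl}-4,4,5,5-tetramethyl-1,3,2-dioxaborolane | CC1(C)OB(C/C=C/Cc2cc(OC)c(OCc3ccccc3)c(OC)c2)OC1(C)C | intermediate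
8 | (E)-4-[4-(benzyloxy)-3,5-dimethoxyphenyl]but-2-en-1-ol | OC/C=C/Cc1cc(OC)c(OCc2ccccc2)c(OC)c1 | intermediate
9 | (E)-4-[4-(benzyloxy)-3,5-dimethoxyphenyl]but-2-en-1-yl methanesulfonate | CS(=O)(=O)OC/C=C/Cc1cc(OC)c(OCc2ccccc2)c(OC)c1 | intermediate
10 | 2-(benzyloxy)-5-[(E)-4-chlorobut-2-en-1-yl]-1,3-dimethoxybenzene | ClC/C=C/Cc1cc(OC)c(OCc2ccccc2)c(OC)c1 | intermediate
11 | (3S,4S)-3,4-bis[4-(benzyloxy)-3,5-dimethoxybenzyl]hexa-1,5-diene | COc1cc(C[C@@H](C=C)[C@H](C=C)Cc2cc(OC)c(OCc3ccccc3)c(OC)c2)cc(OC)c1OCc1ccccc1 | intermediate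
12 | (3R,4R)-3,4-bis[4-(benzyloxy)-3,5-dimethoxybenzyl]hexane-1,2,5,6-tetraol (C2/C5 epimer mixture) | COc1cc(C[C@@H](C(O)CO)[C@H](C(O)CO)Cc2cc(OC)c(OCc3ccccc3)c(OC)c2)cc(OC)c1OCc1ccccc1 | intermediate
13 | (2R,3R)-2,3-bis[4-(benzyloxy)-3,5-dimethoxybenzyl]butanedial | COc1cc(C[C@@H](C=O)[C@H](C=O)Cc2cc(OC)c(OCc3ccccc3)c(OC)c2)cc(OC)c1OCc1ccccc1 | intermediate
14 | (2R,3R)-2,3-bis[4-(benzyloxy)-3,5-dimethoxybenzyl]butane-1,4-diol | COc1cc(C[C@@H](CO)[C@H](CO)Cc2cc(OC)c(OCc3ccccc3)c(OC)c2)cc(OC)c1OCc1ccccc1 | intermediate
15 | (2R,3R)-2,3-bis(4-hydroxy-3,5-dimethoxybenzyl)butane-1,4-diol (5,5'-dimethoxysecoisolariciresinol) | COc1cc(C[C@@H](CO)[C@H](CO)Cc2cc(OC)c(O)c(OC)c2)cc(OC)c1O | target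

**Step count**

Total: 10 steps. Longest linear sequence: 9 steps (1, 2, 4, 5, 6, 7, 8, 9, 10); the boronate branch (step 3) joins at step 6.

**Steps most likely to fail**

Step 6. The 3,3'-reductive elimination may give incomplete stereocontrol, either by leakage through a boat-like pairing to the meso diene or by weak enantioface pairing. Competing β-hydride elimination from the benzylic CH2 of the allyl–palladium intermediates, or bond formation at the unsubstituted termini to linear dienes, may also erode the yield. The fallback replaces the catalytic coupling by an auxiliary-controlled oxidative enolate dimerisation; it sets out from 3 and returns to the route at 14, bypassing 11 to 13.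
- Hydroboration–oxidation of 3 (9-BBN, THF; then NaOH, H2O2) should give 3-[4-(benzyloxy)-3,5-dimethoxyphenyl]propan-1-ol F1.
- Oxidation (catalytic TEMPO, PhI(OAc)2, MeCN/H2O) should give 3-[4-(benzyloxy)-3,5-dimethoxyphenyl]propanoic acid F2.
- Mixed-anhydride acylation (PivCl, Et3N, THF; then (S)-4-isopropyloxazolidin-2-one, LiCl) should give (S)-3-{3-[4-(benzyloxy)-3,5-dimethoxyphenyl]propanoyl}-4-isopropyloxazolidin-2-one F3.
- Oxidative homocoupling of its lithium enolate (LDA, THF, −78 °C; then TiCl4) should join the two α-carbons on the face away from the isopropyl groups and give the (2R,3R)-2,3-bis[4-(benzyloxy)-3,5-dimethoxybenzyl]succinyl bis-oxazolidinone F4.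
- Reductive removal of the auxiliary (LiBH4, THF/MeOH, 0 °C) should deliver 14.

Step 8. Enolisation of the dialdehyde during cleavage or work-up may epimerise the two α-stereocentres, and acid-promoted cyclisation and dehydration may drain material toward a furan. The fallback avoids a free dialdehyde; it sets out from 11 and returns at 14, bypassing 12 and 13. Ozonolysis of 11 (O3, CH2Cl2, −78 °C, stopped at a Sudan III end point to spare the electron-rich arenes) should give the (2R,3R)-1,4-bis[4-(benzyloxy)-3,5-dimethoxyphenyl]-2,3-di(1,2,4-trioxolan-3-yl)butane F5. This is reduced in the same flask (NaBH4, MeOH, −78 to 0 °C) straight to 14.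

Step 3. β-Hydride elimination from the allyl–nickel intermediate may give the 1-arylbuta-1,3-diene, and the allylboronate may suffer protodeboronation or allylic transposition on purification. The fallback builds the C=C bond with boron already in place; it sets out from 3 and returns at 7. Cross-metathesis of 3 with commercial allylboronic acid pinacol ester (Ru carbene, 1,4-benzoquinone, CH2Cl2, 40 °C) should give 7 as an E-rich mixture, which the π–σ–π equilibration in step 6 should tolerate. This detour makes no compound outside the compound list (entry F0).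

**Further compounds**

F1 | step 6 | 3-[4-(benzyloxy)-3,5-dimethoxyphenyl]propan-1-ol | OCCCc1cc(OC)c(OCc2ccccc2)c(OC)c1
F2 | step 6 | 3-[4-(benzyloxy)-3,5-dimethoxyphenyl]propanoic acid | OC(=O)CCc1cc(OC)c(OCc2ccccc2)c(OC)c1
F3 | step 6 | (S)-3-{3-[4-(benzyloxy)-3,5-dimethoxyphenyl]propanoyl}-4-isopropyloxazolidin-2-one | CC(C)[C@H]1COC(=O)N1C(=O)CCc1cc(OC)c(OCc2ccccc2)c(OC)c1
F4 | step 6 | (2R,3R)-2,3-bis[4-(benzyloxy)-3,5-dimethoxybenzyl]-1,4-bis[(S)-4-isopropyl-2-oxooxazolidin-3-yl]butane-1,4-dione | CC(C)[C@H]1COC(=O)N1C(=O)[C@H](Cc1cc(OC)c(OCc2ccccc2)c(OC)c1)[C@@H](Cc1cc(OC)c(OCc2ccccc2)c(OC)c1)C(=O)N1[C@@H](C(C)C)COC1=O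
F5 | step 8 | (2R,3R)-1,4-bis[4-(benzyloxy)-3,5-dimethoxyphenyl]-2,3-di(1,2,4-trioxolan-3-yl)butane (epimer mixture at the trioxolane carbons) | COc1cc(C[C@@H](C2OCOO2)[C@H](C2OCOO2)Cc2cc(OC)c(OCc3ccccc3)c(OC)c2)cc(OC)c1OCc1ccccc1
F0 | step 3 | none | none
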